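In the closed flask of the winter set-up nothing enters or leaves, so a difference between two concentrations can hold through the run, and that difference is my handle on this flask.

the same everywhere: substrate 12 mM; partner B 3.00 equiv

| run | partner A | remark | time |
|---|---|---|---|
| spring | 1.10 equiv | a single well-mixed tank run continuously and read at steady state, 4.0 h in it on average |  |
| midnight | 1.10 equiv | a single well-mixed tank run continuously and read at steady state, 12.0 h in it on average |  |
| winter | 1.10 equiv | everything together in a closed stirred flask, run for 4.0 h | 4.0 h |
| summer | 1.10 equiv (fed, over 4.00 h) | all but partner A at the start; partner A goes in evenly over 4.00 h, the run ends at 4.0 h | 4.0 h |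

- the set-up with the highest amount of open intermediate at the outlet or at the end, in percent of the substrate put in ("none" if the first two lie within 2 percentage points) (spring / midnight / winter / summer / none)
- amount of open intermediate at the outlet or at the end, in percent of the substrate put in, spring
- amount of open intermediate at the outlet or at the end, in percent of the substrate put in, midnight
- amount of open intermediate at the outlet or at the end, in percent of the substrate put in, winter
- amount of open intermediate at the outlet or at the end, in percent of the substrate put in, summer

- in percentages every species weighs as the substrate in it: one homo product counts as two
- two of one species on the left: rate k times its square, two consumed each time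
- the stated concentrations are those of everything mixed, before any reaction; amounts are the same in each set-up
- the feed brings no volume worth counting
- run time (winter): 4.0 h

    substrate + partner B → open intermediate (k1 = 16 M⁻¹ h⁻¹)
    partner B + partner A → second intermediate (k2 = 260 M⁻¹ h⁻¹)
    open intermediate + second intermediate → target (k3 = 31 M⁻¹ h⁻¹)
    2 open intermediate → homo product (k4 = 4.6 M⁻¹ h⁻¹)
    target ⇌ isomer of the product (K5 = 17, k5 = 0.093 h⁻¹)

*Which reaction comes first in winter?* Partner B with partner A. Partner B's half-life by that step, with partner A held at its charge, is 0.20 h, against 1.2 h for substrate with partner B. That is shorter, so I take partner A's charge out of partner B at the start.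

*What remains for the substrate?* The margin, [partner B] − [substrate], which is 10.8 mM. The first step takes one of each out, which leaves the margin unchanged.

*And the integrated rate law?* For a second-order step with unequal concentrations, the ratio [partner B]/[substrate] grows exponentially at 16 M⁻¹ h⁻¹ times the margin, which is 0.173 h⁻¹. The ratio starts at 1.90 and reaches 3.79 at 4.0 h. Since [substrate] is the margin divided by that ratio less one, the winter flask holds 3.87 mM, with 67.8% of the substrate converted.

*But summer's partner A trickles in, so the margin isn't constant. What then?* In the summer flask it slides down from 24.0 mM towards 10.8 mM. I use the mean, 17.4 mM, crudely, which gives about 2.69 mM of substrate and 77.6% converted. My reckoning stops there: it gives the converted share and not the amount of open intermediate.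

The forecast gives 23.3% for spring, 19.1% for midnight, 30.5% for winter and 41.5% for summer, and it names summer. Its ground for the fed run, where I stands for open intermediate, is that “I builds faster and is drained later”.

The simulation gives 23.2% for spring, 19.0% for midnight, 29.8% for winter and 41.6% for summer, so summer leads by 12 percentage points over winter.

At 4.0 h in the winter flask, the margin gives open intermediate forming at 0.908 mM h⁻¹; the balance, using the readings 29.8% and 3.28% of homo product, leaves about 9.04 mM of second intermediate, so the third step removes it at 1.00 mM h⁻¹, which is faster than that formation. At the end of the summer run, the feed rate over 260 M⁻¹ h⁻¹ times [partner B] leaves about 0.879 mM of partner A unreacted, my substrate figure gives formation at about 0.619 mM h⁻¹, and the same balance, with 8.06% of homo product and that partner A counted, leaves about 8.98 mM of second intermediate, so formation is slower than removal, at 1.39 mM h⁻¹.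

The constants are assumed; what happens was integrated by code.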